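(The constants used here are invented; the rest is arithmetic.)

Two questions stand on this flask, how much target it holds at the end and how near saturation its solution is, and beside it stands a neighbour that differs only in having less catalyst.

substrate 20 mM; gas phase 0.65 mM (held); catalyst 0.5 mol%; time 2.5 min

- target at 2.5 min, in percent of the substrate charged
- concentration of dissolved gas in solution at 2.5 min, in percent of saturation

- at the start none of the gas is dissolved
- run time (flask): 2.5 min

    gas phase ⇌ dissolved gas, rate k1*(csat - [dissolved gas]) (k1 = 0.45 /s, csat = 0.65 mM)
    substrate + dissolved gas + catalyst → catalyst + target (k2 = 2.9 × 10⁵ /M²/s)
    dissolved gas + target → over-reaction product (k3 = 11 /M/s)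
    dissolved gas + catalyst ⇌ idle complex, settled at all times (K4 = 76000 /M)

We count lifetimes. Gas enters the solution of our flask with a lifetime of 2.22 s, far shorter than the run, so we reckon at saturation, where nearly all of the catalyst sits as idle complex and 0.00198 mM stays free. Over-reaction is then a pseudo-first-order loss of target, and the quantity we carry is the lifetime of target against over-reaction, one over its rate constant times the saturation concentration: 140 s. With substrate held at its charge, making and loss balance at a ceiling, the making rate times this lifetime, of 5.23% of the substrate charged. The run lasts 1.07 lifetimes, so we reckon target at 65.8% of the ceiling, which is 3.44% of the substrate charged. With that amount of target at the end of the run, we reckon that making and over-reaction together take 0.0124 mM/s of gas, which transfer matches with the solution at 95.8% of saturation.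

The neighbour has 0.3 mol% of catalyst, less than our 0.5 mol%. Reckoned at saturation, its target lifetime contains no catalyst, so we give it the same count of lifetimes, but its free catalyst shrinks with the charge, so its ceiling falls to 3.14% and we expect it to end lower in that proportion.

The forecast gives 3.4% and 96%, arguing that “The gas saturates within seconds”.

The simulation gives 3.38% of target and 96.0% of saturation for our flask. At 1.25 min that flask held 2.15% of target, where 0.536 lifetimes under the ceiling give 2.17%. For the neighbour, the same lifetime under its lower ceiling gives 2.07%, and that flask ends with 2.04% of target.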